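**Retrosynthetic overview**
1. Ring numbering used below: C1 = C(CH3)(OH), C2 = CH carrying the side chain, C3 = C(CH3)2, C4 = CH(OH), C5 and C6 = CH2. The aryl ether is made last, by Mitsunobu coupling of umbelliferone 22 with the primary hydroxyl of tetraol 21.
2. C4–OH comes from hydroxyl-directed epoxidation of the C4=C5 alkene 18 and hydride opening at C5 (direct hydride reduction of the C4 ketone would enter anti to the side chain and give the epimer, so the ketone is first turned into the alkene by a Shapiro reaction). C1–OH comes from Baeyer–Villiger oxidation of a C1 formyl group with retention, and the second C3 methyl from methylation of a silyl enol ether.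
3. Key disconnection: C1–C2 and C5–C6, both made in one catalytic enantioselective Diels–Alder reaction of 2-siloxy diene 9 with methacrolein 10. This is the only ring-forming step.
4. Enabling feature: in the six-membered ring the oxygen-bearing C4 is flanked by the non-stereogenic gem-dimethyl carbon C3 and stands para to the quaternary O/CH3-bearing C1. C4–O can therefore be the 2-siloxy group of the diene (para director), C3 the enol-ether carbon that takes its second methyl after the cycloaddition, and C1 the alpha-carbon of methacrolein (CHO as masked OH).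
5. Diene 9 comes from (R)-linalool 1, which supplies the side-chain carbinol centre: hydroboration, acetonide, ozonolysis, Wittig reaction with ylide 7, silyl dienol ether.

Key step: step 6

Remark: Diox = (4R)-2,2,4-trimethyl-1,3-dioxan-4-yl.
Assumption: the (S)-configured catalyst of step 6 is taken to deliver the (1S,2S) adduct, following the accepted facial model for 2-substituted acroleins; if the sense proves opposite, its (R) antipode is used and nothing else changes.

**Step 1**
Reactants: 1 (R)-(−)-linalool
Product: 3 (3R)-3,7-dimethyloct-6-ene-1,3-diol, via bis-boryl adduct 2 (not isolated)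
Conditions: 9-BBN (2.2 equiv), THF, 0 °C → rt; then NaOH, H2O2, H2O, 0 °C → rt
Reagents that add atoms: hydrogen peroxide, OO
Why: Hydroboration–oxidation, in which 9-BBN should add anti-Markovnikov to the monosubstituted vinyl group only and leave the trisubstituted alkene and the chiral-pool carbinol centre untouched.

**Step 2**
Reactants: 3 (3R)-3,7-dimethyloct-6-ene-1,3-diol
Product: 4 (4R)-2,2,4-trimethyl-4-(4-methylpent-3-en-1-yl)-1,3-dioxane
Conditions: 2,2-dimethoxypropane, PPTS (cat.), CH2Cl2, rt
Reagents that add atoms: 2,2-dimethoxypropane, COC(C)(C)OC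
Why: Acid-catalysed transketalisation should close the six-membered acetonide of the 1,3-diol and mask both hydroxyls in one temporary ring.

**Step 3**
Reactants: 4 (4R)-2,2,4-trimethyl-4-(4-methylpent-3-en-1-yl)-1,3-dioxane
Product: 6 3-(Diox)propanal, via ozonide 5 (not isolated)
Conditions: O3, CH2Cl2, −78 °C; then PPh3, −78 °C → rt
Reagents that add atoms: ozone, [O-][O+]=O
Why: Ozonolysis with reductive work-up cleaves the only alkene to the aldehyde, which cannot form a lactol because the gamma-hydroxyl is tied up in the acetonide.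

**Step 4**
Reactants: 6 3-(Diox)propanal; 7 3-(triphenyl-λ5-phosphanylidene)butan-2-one
Product: 8 (3E)-3-methyl-6-(Diox)hex-3-en-2-one
Conditions: toluene, 90 °C
Reagents that add atoms: 7 3-(triphenyl-λ5-phosphanylidene)butan-2-one, CC(=O)C(C)=P(c1ccccc1)(c1ccccc1)c1ccccc1
Why: Wittig olefination with a stabilised, alpha-branched ylide, which should give the trisubstituted enone with E geometry.

**Step 5**
Reactants: 8 (3E)-3-methyl-6-(Diox)hex-3-en-2-one
Product: 9 triisopropyl{[(3E)-3-methyl-6-(Diox)hexa-1,3-dien-2-yl]oxy}silane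
Conditions: i-Pr3SiOTf, Et3N, Et2O, 0 °C → rt
Reagents that add atoms: triisopropylsilyl triflate, CC(C)[Si](C(C)C)(C(C)C)OS(=O)(=O)C(F)(F)F
Why: Soft enolisation (silyl triflate and amine) should remove a proton from the alpha′-methyl group of the O-silylated enone and give the cross-conjugated 2-siloxy diene with the E alkene intact.

**Step 6**
Reactants: 9 triisopropyl{[(3E)-3-methyl-6-(Diox)hexa-1,3-dien-2-yl]oxy}silane; 10 methacrolein
Product: 11 (1S,2S)-1,3-dimethyl-2-[2-(Diox)ethyl]-4-(triisopropylsilyloxy)cyclohex-3-ene-1-carbaldehyde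
Conditions: (S)-1-(2-methylphenyl)-3,3-diphenyltetrahydro-1H,3H-pyrrolo[1,2-c][1,3,2]oxazaborole (20 mol %), Tf2NH (18 mol %), CH2Cl2, −78 °C
Reagents that add atoms: 10 methacrolein, CC(=C)C=O
Why: The enal is bound to the cationic boron catalyst through its carbonyl oxygen and reacts in a concerted, asynchronous, normal-demand [4+2] cycloaddition in which the C5–C6 bond (unsubstituted diene terminus to enal beta-carbon) runs ahead of the C1–C2 bond. The closest known reaction type is the oxazaborolidinium-catalysed enantioselective Diels–Alder reaction of 2-substituted acroleins with 2-(trialkylsilyloxy)-1,3-dienes, a class that includes 3-methyl-4-substituted dienes of this pattern. The cyclohexene ring is closed in the intermolecular [4+2] mode, both ring bonds being made suprafacially on each partner in the same event. The quaternary C1 centre is set by the catalyst, which holds the formyl group by B–O coordination and a formyl C–H···O contact and screens one face of the enal with an aryl group; C2 is set relative to C1 by the exo-formyl transition state usual for alpha-substituted acroleins acting on the E-configured diene terminus, which places the side chain cis to the C1 methyl and trans to the formyl group. The step needs regiocontrol, exo selectivity and one enal face: the siloxy group makes the CH2 terminus the most nucleophilic diene carbon (formyl-bearing carbon para to the siloxy carbon, reinforced by the ortho-directing terminal alkyl group), the alpha-methyl group favours exo, and the face is chosen by the catalyst because the dioxane stereocentre is too remote to interfere.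

**Step 7**
Reactants: 11 (1S,2S)-1,3-dimethyl-2-[2-(Diox)ethyl]-4-(triisopropylsilyloxy)cyclohex-3-ene-1-carbaldehyde
Product: 13 (1S,2R)-1,3,3-trimethyl-4-oxo-2-[2-(Diox)ethyl]cyclohexane-1-carbaldehyde, via ammonium enolate 12 (not isolated)
Conditions: Bu4N[Ph3SiF2] (1.2 equiv), MeI (excess), THF, −40 → 0 °C
Reagents that add atoms: iodomethane, CI
Why: Fluoride-induced regiospecific enolate generation from the silyl enol ether and C-methylation at C3, which becomes the non-stereogenic gem-dimethyl carbon, while the non-enolisable neopentylic aldehyde should be too hindered to intercept the tetrasubstituted enolate.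

**Step 8**
Reactants: 13 (1S,2R)-1,3,3-trimethyl-4-oxo-2-[2-(Diox)ethyl]cyclohexane-1-carbaldehyde
Product: 15 (3S,4S)-4-hydroxy-2,2,4-trimethyl-3-[2-(Diox)ethyl]cyclohexan-1-one, via keto formate 14 (not isolated)
Conditions: mCPBA, CH2Cl2, 0 °C → rt; then MeOH, K2CO3, rt
Reagents that add atoms: mCPBA, OOC(=O)c1cccc(Cl)c1
Why: Baeyer–Villiger oxidation of the alpha-quaternary aldehyde, in which the tertiary alkyl group should migrate with retention faster than the hindered ring ketone is oxidised, followed by methanolysis of the formate to the C1 tertiary alcohol trans to the side chain.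

**Step 9**
Reactants: 15 (3S,4S)-4-hydroxy-2,2,4-trimethyl-3-[2-(Diox)ethyl]cyclohexan-1-one
Product: 16 N′-{(1E,3S,4S)-4-hydroxy-2,2,4-trimethyl-3-[2-(Diox)ethyl]cyclohexylidene}-4-methylbenzenesulfonohydrazide
Conditions: TsNHNH2, PPTS (cat.), MgSO4, THF, 50 °C
Reagents that add atoms: 4-methylbenzenesulfonohydrazide, Cc1ccc(cc1)S(=O)(=O)NN
Why: Condensation of the only remaining carbonyl group to the tosylhydrazone, with the sulfonamide nitrogen expected on the side of C5, away from the gem-dimethyl carbon.

**Step 10**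
Reactants: 16 N′-{(1E,3S,4S)-4-hydroxy-2,2,4-trimethyl-3-[2-(Diox)ethyl]cyclohexylidene}-4-methylbenzenesulfonohydrazide
Product: 18 (1S,6S)-1,5,5-trimethyl-6-[2-(Diox)ethyl]cyclohex-3-en-1-ol, via vinyllithium 17 (not isolated)
Conditions: n-BuLi (4 equiv), TMEDA, THF, −78 °C → rt; then H2O
Reagents that add atoms: none
Why: Shapiro reaction, in which the trianion loses sulfinate and N2 to give the C4 vinyllithium (only C5 carries alpha-hydrogens), protonated on quench to the C4=C5 alkene.

**Step 11**
Reactants: 18 (1S,6S)-1,5,5-trimethyl-6-[2-(Diox)ethyl]cyclohex-3-en-1-ol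
Product: 19 (1R,3S,4S,6S)-3,5,5-trimethyl-4-[2-(Diox)ethyl]-7-oxabicyclo[4.1.0]heptan-3-ol
Conditions: VO(acac)2 (cat.), t-BuOOH, CH2Cl2, 0 °C → rt
Reagents that add atoms: tert-butyl hydroperoxide, CC(C)(C)OO
Why: Hydroxyl-directed epoxidation of the homoallylic alcohol should deliver oxygen to the ring face of the C1 hydroxyl, which is also the face away from the side chain and the C1 methyl, so that the new C4–O bond is cis to C1–OH.

**Step 12**
Reactants: 19 (1R,3S,4S,6S)-3,5,5-trimethyl-4-[2-(Diox)ethyl]-7-oxabicyclo[4.1.0]heptan-3-ol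
Product: 20 (1S,2S,4R)-1,3,3-trimethyl-2-[2-(Diox)ethyl]cyclohexane-1,4-diol
Conditions: LiAlH4, THF, 0 °C → reflux; aqueous work-up
Reagents that add atoms: none
Why: Reductive epoxide opening by hydride at C5, the carbon remote from the neopentylic C4 (trans-diaxial opening, the standard way to an axial carbinol next to a gem-dimethyl carbon), leaves the C4–O bond untouched and should give the cis-1,4-diol.

**Step 13**
Reactants: 20 (1S,2S,4R)-1,3,3-trimethyl-2-[2-(Diox)ethyl]cyclohexane-1,4-diol
Product: 21 (1S,2S,4R)-2-[(3R)-3,5-dihydroxy-3-methylpentyl]-1,3,3-trimethylcyclohexane-1,4-diol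
Conditions: PPTS, MeOH, 40 °C
Reagents that add atoms: none
Why: Acid-catalysed transketalisation to methanol removes the acetonide under conditions mild enough for the tertiary alcohols.

**Step 14**
Reactants: 21 (1S,2S,4R)-2-[(3R)-3,5-dihydroxy-3-methylpentyl]-1,3,3-trimethylcyclohexane-1,4-diol; 22 umbelliferone
Product: 23 7-{[(3R)-5-[(1S,3R,6S)-3,6-dihydroxy-2,2,6-trimethylcyclohexyl]-3-hydroxy-3-methylpentyl]oxy}-2H-chromen-2-one
Conditions: PPh3, DIAD, THF, 0 °C → rt
Reagents that add atoms: 22 umbelliferone, Oc1ccc2ccc(=O)oc2c1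
Why: Mitsunobu etherification, in which only the primary hydroxyl should be activated (the secondary one is neopentylic, the other two tertiary) and displaced by the acidic phenol of umbelliferone.

**Compound list**
1 | (R)-(−)-linalool, (3R)-3,7-dimethylocta-1,6-dien-3-ol | C=C[C@](C)(O)CCC=C(C)C | starting material
2 | bis-boryl adduct, (3S)-1-(9-borabicyclo[3.3.1]nonan-9-yl)-3-(9-borabicyclo[3.3.1]nonan-9-yloxy)-3,7-dimethyloct-6-ene | CC(C)=CCC[C@@](C)(OB1C2CCCC1CCC2)CCB1C2CCCC1CCC2 | intermediate
3 | (3R)-3,7-dimethyloct-6-ene-1,3-diol | CC(C)=CCC[C@@](C)(O)CCO | intermediate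
4 | (4R)-2,2,4-trimethyl-4-(4-methylpent-3-en-1-yl)-1,3-dioxane | CC(C)=CCC[C@@]1(C)OC(C)(C)OCC1 | intermediate
5 | ozonide, 3,3-dimethyl-5-[2-(Diox)ethyl]-1,2,4-trioxolane (mixture at the trioxolane CH) | CC1(C)OOC(CC[C@@]2(C)OC(C)(C)OCC2)O1 | intermediate
6 | 3-(Diox)propanal | O=CCC[C@@]1(C)OC(C)(C)OCC1 | intermediate
7 | 3-(triphenyl-λ5-phosphanylidene)butan-2-one | CC(=O)C(C)=P(c1ccccc1)(c1ccccc1)c1ccccc1 | starting material
8 | (3E)-3-methyl-6-(Diox)hex-3-en-2-one | CC(=O)/C(C)=C/CC[C@@]1(C)OC(C)(C)OCC1 | intermediate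
9 | triisopropyl{[(3E)-3-methyl-6-(Diox)hexa-1,3-dien-2-yl]oxy}silane | C=C(O[Si](C(C)C)(C(C)C)C(C)C)/C(C)=C/CC[C@@]1(C)OC(C)(C)OCC1 | intermediate
10 | methacrolein, 2-methylprop-2-enal | CC(=C)C=O | starting material
11 | (1S,2S)-1,3-dimethyl-2-[2-(Diox)ethyl]-4-(triisopropylsilyloxy)cyclohex-3-ene-1-carbaldehyde (formyl trans to side chain) | CC1=C(O[Si](C(C)C)(C(C)C)C(C)C)CC[C@](C)(C=O)[C@H]1CC[C@@]2(C)OC(C)(C)OCC2 | intermediate
12 | ammonium enolate, tetrabutylammonium salt of the desilylated enolate of 11 | CC1=C([O-])CC[C@](C)(C=O)[C@H]1CC[C@@]2(C)OC(C)(C)OCC2.CCCC[N+](CCCC)(CCCC)CCCC | intermediate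
13 | (1S,2R)-1,3,3-trimethyl-4-oxo-2-[2-(Diox)ethyl]cyclohexane-1-carbaldehyde | CC1(C)C(=O)CC[C@](C)(C=O)[C@H]1CC[C@@]2(C)OC(C)(C)OCC2 | intermediate
14 | keto formate, (1S,2S)-1,3,3-trimethyl-4-oxo-2-[2-(Diox)ethyl]cyclohexyl formate | CC1(C)C(=O)CC[C@](C)(OC=O)[C@H]1CC[C@@]2(C)OC(C)(C)OCC2 | intermediate
15 | (3S,4S)-4-hydroxy-2,2,4-trimethyl-3-[2-(Diox)ethyl]cyclohexan-1-one | CC1(C)C(=O)CC[C@](C)(O)[C@H]1CC[C@@]2(C)OC(C)(C)OCC2 | intermediate
16 | N′-{(1E,3S,4S)-4-hydroxy-2,2,4-trimethyl-3-[2-(Diox)ethyl]cyclohexylidene}-4-methylbenzenesulfonohydrazide | CC1(C)/C(=N/NS(=O)(=O)c2ccc(C)cc2)CC[C@](C)(O)[C@H]1CC[C@@]3(C)OC(C)(C)OCC3 | intermediate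
17 | vinyllithium, C4-lithio alkene as its lithium C1-alkoxide | CC1(C)C([Li])=CC[C@](C)(O[Li])[C@H]1CC[C@@]2(C)OC(C)(C)OCC2 | intermediate
18 | (1S,6S)-1,5,5-trimethyl-6-[2-(Diox)ethyl]cyclohex-3-en-1-ol | CC1(C)C=CC[C@](C)(O)[C@H]1CC[C@@]2(C)OC(C)(C)OCC2 | intermediate
19 | (1R,3S,4S,6S)-3,5,5-trimethyl-4-[2-(Diox)ethyl]-7-oxabicyclo[4.1.0]heptan-3-ol (epoxide cis to OH) | CC1(C)[C@@H]2O[C@@H]2C[C@](C)(O)[C@H]1CC[C@@]3(C)OC(C)(C)OCC3 | intermediate
20 | (1S,2S,4R)-1,3,3-trimethyl-2-[2-(Diox)ethyl]cyclohexane-1,4-diol | CC1(C)[C@H](O)CC[C@](C)(O)[C@H]1CC[C@@]2(C)OC(C)(C)OCC2 | intermediate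
21 | (1S,2S,4R)-2-[(3R)-3,5-dihydroxy-3-methylpentyl]-1,3,3-trimethylcyclohexane-1,4-diol | CC1(C)[C@H](O)CC[C@](C)(O)[C@H]1CC[C@@](C)(O)CCO | intermediate
22 | umbelliferone, 7-hydroxy-2H-chromen-2-one | Oc1ccc2ccc(=O)oc2c1 | starting material
23 | 7-{[(3R)-5-[(1S,3R,6S)-3,6-dihydroxy-2,2,6-trimethylcyclohexyl]-3-hydroxy-3-methylpentyl]oxy}-2H-chromen-2-one | CC1(C)[C@H](O)CC[C@](C)(O)[C@H]1CC[C@@](C)(O)CCOc1ccc2ccc(=O)oc2c1 | target

**Step count and risks**
Total step count: 14. Longest linear sequence: 14 steps (from 1).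

Steps most likely to fail:

Step 6. Catalyst control may be lost, by binding of the Lewis-basic dioxane to the boron catalyst or by a background reaction, which would erode facial and exo selectivity. Fallback, setting out from 9 and 10 and coming back at 11: the cycloaddition is promoted by the achiral Lewis acid EtAlCl2 in CH2Cl2 at −78 °C. Regiochemistry is a property of the siloxy diene and should be kept, but both ring antipodes form. Because the dioxane centre is already fixed, 11 and its ring-antipodal diastereomer (1R,2R)-adduct F1 are diastereomers; they are separated by preparative chromatography and 11 re-enters at step 7.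

Step 7. Proton transfer between the naked enolate and the product ketone may lead to enolate equilibration and over-methylation at C5, or the aldehyde may capture the enolate. Fallback, setting out from 11 and coming back at 13: Simmons–Smith cyclopropanation of the enol ether (Et2Zn, CH2I2, CH2Cl2, 0 °C) gives siloxycyclopropane F2. Bu4NF frees cyclopropanol F3, and K2CO3 in MeOH opens it by cleavage of the bond to the unsubstituted ring carbon, which is protonated to the second C3 methyl group, giving 13.

Step 8. Hydride may migrate in place of the tertiary alkyl group (oxidation to the acid), or the ring ketone may undergo competing Baeyer–Villiger oxidation. Fallback, setting out from 13 and coming back at 15: Pinnick oxidation (NaClO2, NaH2PO4, 2-methylbut-2-ene, t-BuOH/H2O) gives keto acid F4. DCC and 1-hydroxypyridine-2(1H)-thione give Barton ester F5. Irradiation under O2 with t-BuSH gives hydroperoxide F6; the planar tertiary C1 radical is expected to be trapped on the face away from the neighbouring side chain, the face the formyl group had occupied. P(OEt)3 reduces F6 to 15.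

**Further compounds**
F1 | step 6 | (1R,2R)-1,3-dimethyl-2-[2-(Diox)ethyl]-4-(triisopropylsilyloxy)cyclohex-3-ene-1-carbaldehyde | CC1=C(O[Si](C(C)C)(C(C)C)C(C)C)CC[C@@](C)(C=O)[C@@H]1CC[C@@]2(C)OC(C)(C)OCC2
F2 | step 7 | siloxycyclopropane of 11 (CH2 added across the enol ether on the face anti to the side chain) | C[C@@]12C[C@]1(O[Si](C(C)C)(C(C)C)C(C)C)CC[C@](C)(C=O)[C@H]2CC[C@@]3(C)OC(C)(C)OCC3
F3 | step 7 | cyclopropanol from F2 | C[C@@]12C[C@]1(O)CC[C@](C)(C=O)[C@H]2CC[C@@]3(C)OC(C)(C)OCC3
F4 | step 8 | (1S,2S)-1,3,3-trimethyl-4-oxo-2-[2-(Diox)ethyl]cyclohexane-1-carboxylic acid | CC1(C)C(=O)CC[C@](C)(C(O)=O)[C@H]1CC[C@@]2(C)OC(C)(C)OCC2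
F5 | step 8 | 2-thioxopyridin-1(2H)-yl (1S,2S)-1,3,3-trimethyl-4-oxo-2-[2-(Diox)ethyl]cyclohexane-1-carboxylate | CC1(C)C(=O)CC[C@](C)(C(=O)ON2C=CC=CC2=S)[C@H]1CC[C@@]3(C)OC(C)(C)OCC3
F6 | step 8 | (3S,4S)-4-hydroperoxy-2,2,4-trimethyl-3-[2-(Diox)ethyl]cyclohexan-1-one | CC1(C)C(=O)CC[C@](C)(OO)[C@H]1CC[C@@]2(C)OC(C)(C)OCC2
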